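**Retrosynthetic overview**

1. Caespitol 12 ⇐ Markovnikov HBr addition to the exocyclic allylic chloride 11 ⇐ ene-type chlorination of cyclohexene 10; the ring halogens go in last, Cl before Br.
2. 10 ⇐ one cationic operation on the acyclic bromohydrin acetate 7: ionisation of the (Z)-allylic acetate closes the cyclohexene (C1–C6 bond) first, and the C11 oxygen then closes the oxane (C7–O bond) in the same flask.
3. 7 ⇐ SN2 bromide opening of epoxide 6 ⇐ reagent-controlled epoxidation of triene 5 (sets C10).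
4. 5 ⇐ cross-metathesis of 4 ⇐ asymmetric allylation of enal 2 (sets C8) ⇐ allylic oxidation of neryl acetate 1.

Assumption: the target is caespitol, (2R,3R,5R)-5-bromo-2-[(1S,3R,4R)-4-bromo-3-chloro-4-methylcyclohexyl]-2,6,6-trimethyloxan-3-ol; atom labels C1–C11 follow the chain of compound 7 (C1 carries the acetate, C6=C7 is the central alkene, C8 the carbinol, C10 the CHBr, C11 the CMe2 carbon).

**Step 1**
Reactants: 1 neryl acetate, (2Z)-3,7-dimethylocta-2,6-dien-1-yl acetate
Product: 2 (2Z,6E)-3,7-dimethyl-8-oxoocta-2,6-dien-1-yl acetate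
Conditions: SeO2 (1.1 equiv), 1,4-dioxane/H2O 20:1, 80 °C
Reagents that add atoms: selenium dioxide, O=[Se]=O
Why: Riley allylic oxidation (ene reaction then [2,3]-sigmatropic shift) attacks the electron-rich 6,7-alkene rather than the acetate-deactivated 2,3-alkene and oxidises only the (E)-methyl group, giving the (E)-enal with no new stereocentre.

**Step 2**
Reactants: 2 (2Z,6E)-3,7-dimethyl-8-oxoocta-2,6-dien-1-yl acetate
Product: 4 (2Z,6E,8R)-8-hydroxy-3,7-dimethylundeca-2,6,10-trien-1-yl acetate, via diisopinocampheylborinate ester 3 (not isolated)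
Conditions: (+)-Ipc2B(allyl) (from (−)-α-pinene, 1.3 equiv), Et2O, −78 °C; then HOCH2CH2NH2, rt
Reagents that add atoms: (+)-B-allyldiisopinocampheylborane, C=CCB([C@H]1C[C@H]2C[C@@H]([C@@H]1C)C2(C)C)[C@H]1C[C@H]2C[C@@H]([C@@H]1C)C2(C)C
Why: Brown allylboration through a chair Zimmerman–Traxler transition state, in which the (−)-α-pinene-derived reagent adds to the Re face of the enal carbonyl (the sense that gives (R)-1-phenylbut-3-en-1-ol from benzaldehyde) and sets C8 as R, while the acetate and the trisubstituted alkenes are inert at −78 °C.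

**Step 3**
Reactants: 4 (2Z,6E,8R)-8-hydroxy-3,7-dimethylundeca-2,6,10-trien-1-yl acetate
Product: 5 (2Z,6E,8R)-8-hydroxy-3,7,11-trimethyldodeca-2,6,10-trien-1-yl acetate
Conditions: 2-methyl-2-butene (excess), second-generation Grubbs catalyst RuCl2(=CHPh)(PCy3)(H2IMes) (5 mol %), CH2Cl2, 40 °C
Reagents that add atoms: 2-methyl-2-butene, CC=C(C)C
Why: Olefin cross-metathesis in which only the monosubstituted alkene engages the ruthenium carbene, the trisubstituted alkenes stay untouched, and excess 2-methyl-2-butene converts the vinyl group into the prenyl group without affecting C8.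

**Step 4**
Reactants: 5 (2Z,6E,8R)-8-hydroxy-3,7,11-trimethyldodeca-2,6,10-trien-1-yl acetate
Product: 6 (2Z,6E,8R)-9-[(2S)-3,3-dimethyloxiran-2-yl]-8-hydroxy-3,7-dimethylnona-2,6-dien-1-yl acetate
Conditions: L-fructose-derived Shi ketone (enantiomer of the usual catalyst, 30 mol %), Oxone (2KHSO5·KHSO4·K2SO4, 1.1 equiv KHSO5), K2CO3, Bu4NHSO4, MeCN/CH2(OMe)2/aq. Na2B4O7 buffer pH 10.5, 0 °C
Reagents that add atoms: potassium peroxymonosulfate KHSO5 (active component of Oxone), [K+].[O-]S(=O)(=O)OO
Why: Shi asymmetric epoxidation, in which the chiral dioxirane reacts fastest with the electron-rich terminal 10,11-alkene (the 6,7- and 2,3-alkenes are deactivated by the allylic OH and OAc) and the L-fructose-derived ketone delivers oxygen through the spiro transition state to give the (S)-epoxide at C10.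

**Step 5**
Reactants: 6 (2Z,6E,8R)-9-[(2S)-3,3-dimethyloxiran-2-yl]-8-hydroxy-3,7-dimethylnona-2,6-dien-1-yl acetate
Product: 7 (2Z,6E,8R,10R)-10-bromo-8,11-dihydroxy-3,7,11-trimethyldodeca-2,6-dien-1-yl acetate
Conditions: Li2NiBr4 (0.4 M in THF, 2 equiv), THF, 0 °C to rt; pH 7 aqueous work-up
Reagents that add atoms: dilithium tetrabromonickelate Li2NiBr4, [Li+].[Li+].Br[Ni-2](Br)(Br)Br
Why: SN2 epoxide opening by soft nucleophilic bromide under non-acidic conditions occurs at the less hindered secondary carbon, inverting C10 to R and leaving the tertiary carbinol at C11.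

**Step 6**
Reactants: 7 (2Z,6E,8R,10R)-10-bromo-8,11-dihydroxy-3,7,11-trimethyldodeca-2,6-dien-1-yl acetate
Product: 10 (2R,3R,5R)-5-bromo-2,6,6-trimethyl-2-[(1S)-4-methylcyclohex-3-en-1-yl]oxan-3-ol, via bis(trimethylsilyl) ether 8 (not isolated), via cyclised trimethylsilyl ether 9 (not isolated)
Conditions: TMSOTf (2.3 equiv), 2,6-di-tert-butyl-4-methylpyridine (2.5 equiv), CH2Cl2 (0.01 M), −78 to −40 °C; then MeOH, citric acid, 0 °C
Reagents that add atoms: none
Why: Proposed new method: under proton-free conditions TMSOTf first caps both hydroxyls (8) and then ionises only the primary (Z)-allylic acetate, the C6=C7 alkene closes onto C1 as in the neryl-to-terpinyl cyclisation to form the cyclohexene, and the C11 silyl ether oxygen captures C7 anti to the new C1–C6 bond through a chair oxane transition state (C10–Br equatorial, C7–methyl axial, C8–OSi axial and near the alkene plane so that C8–H faces the incoming C1), so the (E)-alkene geometry and anti addition set C6 as S and C7 as R before silyl loss gives 9; the closest known reactions are the acid-promoted cyclisation of nerolidol and farnesol derivatives to bisabolols and hydroxyl- or silyl ether-terminated cation–olefin (polyene) cyclisations.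

**Step 7**
Reactants: 10 (2R,3R,5R)-5-bromo-2,6,6-trimethyl-2-[(1S)-4-methylcyclohex-3-en-1-yl]oxan-3-ol
Product: 11 (2R,3R,5R)-5-bromo-2-[(1S,3R)-3-chloro-4-methylidenecyclohexyl]-2,6,6-trimethyloxan-3-ol
Conditions: Ca(OCl)2, CO2 (dry ice), CH2Cl2/H2O, 0 °C
Reagents that add atoms: Ca(OCl)2, [Ca+2].[O-]Cl.[O-]Cl
Why: Ionic ene-type allylic chlorination by HOCl, in which electrophilic chlorine adds to the ring CH carbon of the trisubstituted alkene from the axial direction (chair-like transition state, trans to the equatorial C6 substituent) and a methyl proton is lost, giving the axial (R)-allylic chloride with an exocyclic methylene, while the hindered alcohol, the ether and the secondary bromide survive the buffered two-phase conditions.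

**Step 8**
Reactants: 11 (2R,3R,5R)-5-bromo-2-[(1S,3R)-3-chloro-4-methylidenecyclohexyl]-2,6,6-trimethyloxan-3-ol
Product: 12 caespitol, (2R,3R,5R)-5-bromo-2-[(1S,3R,4R)-4-bromo-3-chloro-4-methylcyclohexyl]-2,6,6-trimethyloxan-3-ol
Conditions: HBr (anhydrous, 1.5 equiv), CH2Cl2, −78 to −40 °C
Reagents that add atoms: hydrogen bromide, Br
Why: Markovnikov hydrobromination in which protonation of the 1,1-disubstituted alkene gives the tertiary cation, the neighbouring axial chlorine bridges it (chloronium participation), and bromide enters anti and axial to give the trans-diaxial tertiary bromide with the R configuration.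

**Compound list**

1 | neryl acetate, (2Z)-3,7-dimethylocta-2,6-dien-1-yl acetate | CC(C)=CCC/C(C)=C\COC(C)=O | starting material
2 | (2Z,6E)-3,7-dimethyl-8-oxoocta-2,6-dien-1-yl acetate | O=C/C(C)=C/CC/C(C)=C\COC(C)=O | intermediate
3 | (2Z,6E,8R)-8-(diisopinocampheylboranyloxy)-3,7-dimethylundeca-2,6,10-trien-1-yl acetate (not isolated) | C=CC[C@@H](OB([C@H]1C[C@H]2C[C@@H]([C@@H]1C)C2(C)C)[C@H]1C[C@H]2C[C@@H]([C@@H]1C)C2(C)C)/C(C)=C/CC/C(C)=C\COC(C)=O | intermediate
4 | (2Z,6E,8R)-8-hydroxy-3,7-dimethylundeca-2,6,10-trien-1-yl acetate | C=CC[C@@H](O)/C(C)=C/CC/C(C)=C\COC(C)=O | intermediate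
5 | (2Z,6E,8R)-8-hydroxy-3,7,11-trimethyldodeca-2,6,10-trien-1-yl acetate | CC(C)=CC[C@@H](O)/C(C)=C/CC/C(C)=C\COC(C)=O | intermediate
6 | (2Z,6E,8R)-9-[(2S)-3,3-dimethyloxiran-2-yl]-8-hydroxy-3,7-dimethylnona-2,6-dien-1-yl acetate | CC1(C)O[C@H]1C[C@@H](O)/C(C)=C/CC/C(C)=C\COC(C)=O | intermediate
7 | (2Z,6E,8R,10R)-10-bromo-8,11-dihydroxy-3,7,11-trimethyldodeca-2,6-dien-1-yl acetate | CC(C)(O)[C@H](Br)C[C@@H](O)/C(C)=C/CC/C(C)=C\COC(C)=O | intermediate
8 | (2Z,6E,8R,10R)-10-bromo-3,7,11-trimethyl-8,11-bis(trimethylsilyloxy)dodeca-2,6-dien-1-yl acetate (not isolated) | CC(C)(O[Si](C)(C)C)[C@H](Br)C[C@@H](O[Si](C)(C)C)/C(C)=C/CC/C(C)=C\COC(C)=O | intermediate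
9 | [(2R,3R,5R)-5-bromo-2,6,6-trimethyl-2-[(1S)-4-methylcyclohex-3-en-1-yl]oxan-3-yl]oxy-trimethylsilane (not isolated) | CC1(C)O[C@](C)([C@H]2CCC(C)=CC2)[C@H](O[Si](C)(C)C)C[C@H]1Br | intermediate
10 | (2R,3R,5R)-5-bromo-2,6,6-trimethyl-2-[(1S)-4-methylcyclohex-3-en-1-yl]oxan-3-ol | CC1(C)O[C@](C)([C@H]2CCC(C)=CC2)[C@H](O)C[C@H]1Br | intermediate
11 | (2R,3R,5R)-5-bromo-2-[(1S,3R)-3-chloro-4-methylidenecyclohexyl]-2,6,6-trimethyloxan-3-ol | CC1(C)O[C@](C)([C@H]2CCC(=C)[C@H](Cl)C2)[C@H](O)C[C@H]1Br | intermediate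
12 | caespitol, (2R,3R,5R)-5-bromo-2-[(1S,3R,4R)-4-bromo-3-chloro-4-methylcyclohexyl]-2,6,6-trimethyloxan-3-ol | CC1(C)O[C@](C)([C@H]2CC[C@@](C)(Br)[C@H](Cl)C2)[C@H](O)C[C@H]1Br | target

**Step count and risks**

Total step count: 8. Longest linear sequence: 8 (fully linear from neryl acetate).

Steps most likely to fail:

Step 6 (the two-ring closure). The C7 cation sits next to a CH–OSi carbon, so a 1,2-hydride shift from C8 (pinacol-type, giving the C8 ketone), proton loss to bisabolene-type dienes, or weak C6/C7 facial control could take over. The fallback sets out from 5 and closes the rings in separate operations. Formolysis (HCO2H, pentane, 0 °C, the conditions that turn nerolidol into bisabolol) cyclises the neryl unit and caps C7 and O8 as formates, giving (2R,3R)-6-methyl-2-[(1S)-4-methylcyclohex-3-en-1-yl]hept-5-ene-2,3-diyl diformate F1. K2CO3 in MeOH then frees (2R,3R)-6-methyl-2-[(1S)-4-methylcyclohex-3-en-1-yl]hept-5-ene-2,3-diol F2. 2,4,4,6-Tetrabromocyclohexa-2,5-dienone in MeNO2 at 0 °C closes the oxane by 6-endo bromoetherification of the C7 hydroxyl onto the prenyl alkene (chair transition state, bromine equatorial). This comes back to the route at 10 and bypasses 6 and 7; the cost is diastereomer separation and the usual oxolane by-product from O8.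

Step 4 (site selectivity of the epoxidation). With the C8 hydroxyl free, the 6,7-alkene is only moderately deactivated and may compete with the 10,11-alkene. The fallback sets out from 5 and enforces selectivity through the substrate. TESCl and imidazole in CH2Cl2 give (2Z,6E,8R)-3,7,11-trimethyl-8-(triethylsilyloxy)dodeca-2,6,10-trien-1-yl acetate F3, whose bulky allylic silyl ether shields and deactivates the 6,7-alkene. The same epoxidation then gives (2Z,6E,8R)-9-[(2S)-3,3-dimethyloxiran-2-yl]-3,7-dimethyl-8-(triethylsilyloxy)nona-2,6-dien-1-yl acetate F4. Bu4NF buffered with AcOH in THF removes the silyl group and comes back to the route at 6.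

Step 7 (ene chlorination). Facial selectivity at the new C–Cl centre, exo- versus endocyclic alkene formation and oxidation of the secondary alcohol are all uncertain. The fallback sets out from 10 and installs both halogens through an epoxide. mCPBA in CH2Cl2 gives both epoxides; only the isomer with the oxirane oxygen cis to the side chain, (2R,3R,5R)-5-bromo-2,6,6-trimethyl-2-[(1S,3S,6R)-6-methyl-7-oxabicyclo[4.1.0]heptan-3-yl]oxan-3-ol F5, opens diaxially at its secondary carbon. Li2CuCl4 in THF opens it to the trans-diaxial chlorohydrin (2R,3R,5R)-5-bromo-2-[(1S,3R,4R)-3-chloro-4-hydroxy-4-methylcyclohexyl]-2,6,6-trimethyloxan-3-ol F6. TMSBr in CH2Cl2 at −20 °C then replaces the tertiary hydroxyl by bromide with retention through the chloronium ion. This comes back to the route at 12 and bypasses 11.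

**Further compounds**

F1 | step 6 | (2R,3R)-6-methyl-2-[(1S)-4-methylcyclohex-3-en-1-yl]hept-5-ene-2,3-diyl diformate | O=CO[C@](C)([C@H]1CCC(C)=CC1)[C@H](OC=O)CC=C(C)C
F2 | step 6 | (2R,3R)-6-methyl-2-[(1S)-4-methylcyclohex-3-en-1-yl]hept-5-ene-2,3-diol | O[C@](C)([C@H]1CCC(C)=CC1)[C@H](O)CC=C(C)C
F3 | step 4 | (2Z,6E,8R)-3,7,11-trimethyl-8-(triethylsilyloxy)dodeca-2,6,10-trien-1-yl acetate | CC(C)=CC[C@@H](O[Si](CC)(CC)CC)/C(C)=C/CC/C(C)=C\COC(C)=O
F4 | step 4 | (2Z,6E,8R)-9-[(2S)-3,3-dimethyloxiran-2-yl]-3,7-dimethyl-8-(triethylsilyloxy)nona-2,6-dien-1-yl acetate | CC1(C)O[C@H]1C[C@@H](O[Si](CC)(CC)CC)/C(C)=C/CC/C(C)=C\COC(C)=O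
F5 | step 7 | (2R,3R,5R)-5-bromo-2,6,6-trimethyl-2-[(1S,3S,6R)-6-methyl-7-oxabicyclo[4.1.0]heptan-3-yl]oxan-3-ol | CC1(C)O[C@](C)([C@H]2CC[C@@]3(C)O[C@H]3C2)[C@H](O)C[C@H]1Br
F6 | step 7 | (2R,3R,5R)-5-bromo-2-[(1S,3R,4R)-3-chloro-4-hydroxy-4-methylcyclohexyl]-2,6,6-trimethyloxan-3-ol | CC1(C)O[C@](C)([C@H]2CC[C@@](C)(O)[C@H](Cl)C2)[C@H](O)C[C@H]1Br
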